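Atom labels used throughout: sesquiterpene carbons C1 (aryl-bearing CH), C2, C3, C4 (CH–CH3, methyl = C15), C5 (C–CH3, methyl = C14), C6 and C7 (cyclopropane CH), C8, C9 (carbonyls), C10 (C–O), C11 (CMe2). Ring A = C1–C2–C3–C4–C5–C10; ring B = C5–C6–C7–C8–C9–C10. Arene: Ar1 (acyl), Ar2 (OH), Ar3 (H), Ar4 (OMe), Ar5 (bonded to C1), Ar6 (bonded to the ring oxygen). β is the face of rings A/B that carries the ether oxygen and C14; α is the opposite face.

## Analysis of the target

Target 25 is an aristolane-type sesquiterpene: a cis-fused decalin (rings A and B) with a gem-dimethylcyclopropane on C6–C7 and an 8,9-dione. Its C1–C10 bond is shared with a dihydrofuran ring that joins it to a 2'-hydroxy-4,4'-dimethoxychalcone. There are six stereocentres. C1, C4, C5 and C10 are contiguous on ring A and carry the aryl group, C15, C14 and the ether oxygen all on the β face; the cyclopropane (C6, C7, C11) lies on the α face, anti to C14. With the labels above the configuration is 1R,4R,5R,6S,7R,10S. C5 and C10 are adjacent fully substituted carbons, and C10 also carries an aryloxy group next to a ketone, which is the main steric problem. The sensitive groups are the non-enolisable 1,2-dione (hydroxide can trigger a benzilic acid shift), the cyclopropyl ketone (strong acid), the chalcone (reducible, a Michael acceptor, able to close to a flavanone with the ortho hydroxyl), and, before the chalcone exists, an aryl methyl ketone whose CH3 is the most acidic C–H in every intermediate. The arene is a phloroglucinol with three differently substituted oxygens, so its regiochemistry must be fixed deliberately. The strategy rests on one feature: the dihydrofuran and ring A share C1–C10 and the four ring A substituents are all cis. That is the pattern left when a (1E,3E)-diene on Ar5 adds across the C10=C5 bond of a cyclic enol ether held on the Ar6 oxygen.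

## Retrosynthetic reasoning

**25 back to 23.** The last two operations are removal of the Ar2–O protecting group (24 to 25) and oxidation of the C8 carbinol to the dione (23 to 24). The dione is placed at the end because it does not tolerate the basic steps; the ketol 23 is the stable carrier of that oxidation level.

**23 back to 21 and 22.** The C6–C11 and C7–C11 bonds are cut. The cyclopropane is the only part of ring B that a cyclohexenone cannot bring along. An 8α-hydroxyl in 21 later becomes the C8 ketone and also steers a zinc carbenoid made from 22 to the α face of C6=C7. The chalcone double bond is electron-poor and should be ignored by this electrophilic reagent.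

**21 back to 20, 19 and 17.** The C8 oxygen and the C6=C7 bond both come from the 7-en-9-one 17 by γ-deprotonation and oxygenation of the extended enolate 18 at C8. Electrophilic attack at C8 is expected on the β face, the wrong face for directing the carbenoid. C8 is therefore taken up to the ene-dione 20 and brought back with hydride from the same β face, which places the hydroxyl α in 21. The forward reduction has to pick C8 over C9 and over the chalcone carbonyl.

**17 back to 15 and 16.** The chalcone Cα=Cβ bond is cut by an aldol condensation. It is placed here, and not at the end, because as long as the acetyl methyl exists no enolate chemistry on ring B can be chemoselective. Once it is condensed, the only enolisable position in 17 is C6. It cannot be placed earlier, because the C2=C3 bond must be hydrogenated first.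

**15 back to 14 and 13.** The C7=C8 bond of 15 comes from dehydrogenation of the saturated ketone 14 by a method that needs no preformed enolate, so the acetyl group is not involved. 14 comes from 13 by hydrogenation of C2=C3.

**13 back to 12.** This is the key disconnection: C1–C10 and C4–C5 are cut together. It removes ring A and the dihydrofuran in one step, clears four stereocentres including both quaternary carbons, and leaves an achiral triene. The forward reaction must control only the absolute face, since the relative configuration is fixed by the tether and the two alkene geometries.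

**12 back to 7 and 11.** The Ar5–C1 bond is cut. A cross-coupling of aryl iodide 7 with dienyl boronate 11 is the last step before the cycloaddition, so the triene is formed near room temperature. 11 comes from 8 and 9 by a boron–Wittig olefination.

**7 back to 3 and 5.** The C10–O bond is cut. The phenoxide of 3 opens epoxy ketone 5 at the carbon next to the carbonyl, and dehydration of the intermediate 6 gives the enol ether. 5 is the epoxide of 4.

**3 back to 1.** Mono-protection of the symmetric diol 1 gives 2, and iodination of 2 ortho to the remaining chelated hydroxyl gives 3. This places the iodine (future Ar5) between the methoxy group and the oxygen that becomes the ring ether, and leaves the protected oxygen as the future free Ar2–OH.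

## Alternatives that were turned down

Alternative 1: Ring A is closed on a carbocycle that does not yet carry the arene, by cutting C1–C10. In the forward direction aldehyde A1, a 4,4-disubstituted cyclohexadienone whose side chain ends in the C1 aldehyde, would undergo a carbene-catalysed intramolecular Stetter reaction. The acyl anion equivalent adds to one of the two diastereotopic enone β-carbons and gives the cis-fused enedione A2.
- For it: desymmetrising Stetter cyclisations of such dienones are well established. The existing C4 stereocentre and the catalyst should control C5 and C10. A2 also emerges with the C6=C7–C8=O enone, the ideal acceptor for an isopropylidene transfer. On ring B this is clearly stronger than the chosen route, which needs steps 9 to 13 to reach a comparable point.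
- Against it: A2 has hydrogen at C10 and a ketone at C1. The aryl–C1 bond, the C10–O bond, the cis relation of both to C14, and the C9 oxidation all remain. They would have to be made on a hindered decalin that offers no stereochemical help, in many further steps.
- Comparison: the chosen key step (12 to 13) is spent on exactly these centres and forms them with the arene already in its final substitution pattern.

Alternative 2: The benzene ring itself is disconnected. Ar5 and Ar6 stay with the terpene as a cyclic ketene acetal, and Ar1 to Ar4 come from a pyrone. In the forward direction the tert-butyldimethylsilyl ketene acetal A3, which already holds rings A and B, the cyclopropane, a C8 dioxolane and all six stereocentres, would add as an electron-rich dienophile across C6 and C3 of the acetyl pyrone A4. Decarboxylative cycloreversion and loss of the silyloxy group would aromatise the adduct to A5.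
- For it: the arene substitution pattern is dictated by the pyrone, so no phenol differentiation or iodination regiochemistry arises, and the polarity is well matched. On arene regiocontrol it is stronger than steps 1 and 2 of the chosen route.
- Against it: it is an endgame and not a solution. A3 presupposes the complete oxygenated aristolane lactone with its two contiguous quaternary carbons, whose synthesis is the real problem and would be a long linear sequence. After A5, C9 must still be oxidised, the ketal and benzyl ether removed, and the chalcone made around a hydrogenolysis.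
- Comparison: the chosen route builds the stereochemical core and the heterocycle in one step from a precursor that is six steps from commercial materials.

Alternative 3: Both carbocycles are cut at once, through C5–C10 and C3–C4, leaving a benzofuran and a cyclopropane joined by the 1,2-dione. In the forward direction triene A6 would cyclise with the furan C2=C3 bond plus the vinyl group as diene and the (E)-but-2-en-2-yl alkene as dienophile. A6 is a 3-vinylbenzofuran whose furan C2 carries the dione chain ending in a cis-disubstituted dimethylcyclopropane. The product A7 has a C1=C2 alkene to be hydrogenated later.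
- For it: it is the most convergent plan. The dione and the cyclopropane are in place, so none of steps 9 to 15 of the chosen route would be needed. The cyclopropane stereocentres could relay the absolute configuration without a chiral catalyst. On step economy after the cycloaddition it is clearly stronger.
- Against it: the dienophile is an unactivated trisubstituted alkene and the diene must give up furan aromaticity, so there is no polarity assistance. The temperatures needed are those at which a cis-2-alkenylcyclopropyl ketone is expected to rearrange (retro-Claisen ring expansion or homo-1,5-hydrogen shift). Both quaternary centres would have to form in this unassisted event, across a flexible dione tether with uncertain facial selectivity. The free acetyl group would then face a Claisen–Schmidt in the presence of the dione.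
- Comparison: the chosen route pays with more steps after the cycloaddition, but it uses an activated, polarity-matched enone dienophile and a robust precursor.

Key step: step 7

## Assumptions

- The sense of induction in step 7 cannot be derived with confidence and has to be established; the ligand enantiomer that gives the drawn configuration is then used.
- Compounds 9 and 22 are taken as purchasable (22 is otherwise one step from acetone hydrazone and iodine).

## Route

Step 1
Reactants: 1 1-(2,6-dihydroxy-4-methoxyphenyl)ethan-1-one
Product: 2 1-[2-hydroxy-4-methoxy-6-(methoxymethoxy)phenyl]ethan-1-one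
Conditions: MOMCl (1.05 equiv), i-Pr2NEt, CH2Cl2, 0 °C to rt
Reagents that add atoms: chloromethyl methyl ether, COCCl
Why: The two hydroxyls of 1 are equivalent, and after the first O-alkylation the remaining one is locked in a hydrogen bond to the acetyl carbonyl and reacts much more slowly, so mono-protection should be selective and it breaks the symmetry of the ring.

Step 2
Reactants: 2 1-[2-hydroxy-4-methoxy-6-(methoxymethoxy)phenyl]ethan-1-one
Product: 3 1-[2-hydroxy-3-iodo-4-methoxy-6-(methoxymethoxy)phenyl]ethan-1-one
Conditions: NIS, DMF, 0 °C to rt
Reagents that add atoms: N-iodosuccinimide, O=C1CCC(=O)N1I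
Why: Electrophilic aromatic iodination; the chelated hydroxyl directs to its own ortho position (between OH and OMe), as is general for 2-hydroxy-4,6-dialkoxyacetophenones, which puts iodine on the future Ar5 next to the oxygen that becomes the ring ether.

Step 3
Reactants: 4 3-methylcyclohex-2-en-1-one
Product: 5 rac-6-methyl-7-oxabicyclo[4.1.0]heptan-2-one (2,3-epoxy-3-methylcyclohexanone)
Conditions: H2O2 (30% aq.), NaOH (cat.), MeOH, 0 °C
Reagents that add atoms: hydrogen peroxide, OO
Why: Weitz–Scheffer nucleophilic epoxidation of the enone; the racemate is sufficient because both stereocentres are removed in step 4.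

Step 4
Reactants: 3 1-[2-hydroxy-3-iodo-4-methoxy-6-(methoxymethoxy)phenyl]ethan-1-one; 5 rac-6-methyl-7-oxabicyclo[4.1.0]heptan-2-one
Product: 7 2-[2-acetyl-6-iodo-5-methoxy-3-(methoxymethoxy)phenoxy]-3-methylcyclohex-2-en-1-one, via β-hydroxy ketone 6 (not isolated)
Conditions: KH (0.3 equiv), THF–DMPU, 70 °C
Reagents that add atoms: none
Why: The potassium phenoxide of 3 opens the epoxide at the carbon α to the carbonyl (an SN2 reaction accelerated by the adjacent C=O), and the tertiary β-hydroxy ketone 6 loses water by E1cB under the same conditions to give the fully substituted 2-aryloxy enone. The alkoxide formed regenerates phenoxide, so the base is catalytic.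

Step 5
Reactants: 8 (E)-but-2-enal; 9 bis(4,4,5,5-tetramethyl-1,3,2-dioxaborolan-2-yl)methane
Product: 11 4,4,5,5-tetramethyl-2-[(1E,3E)-penta-1,3-dien-1-yl]-1,3,2-dioxaborolane, via lithiated diborylmethane 10 (not isolated)
Conditions: TMPH, n-BuLi, THF, 0 °C; 9; then 8, −78 °C to rt
Reagents that add atoms: none
Why: Boron–Wittig olefination: the α-boryl carbanion 10 adds to the aldehyde and syn-elimination of a boron oxide gives the (E)-alkenyl boronate, with the existing E double bond untouched.

Step 6
Reactants: 7 2-[2-acetyl-6-iodo-5-methoxy-3-(methoxymethoxy)phenoxy]-3-methylcyclohex-2-en-1-one; 11 4,4,5,5-tetramethyl-2-[(1E,3E)-penta-1,3-dien-1-yl]-1,3,2-dioxaborolane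
Product: 12 2-{2-acetyl-5-methoxy-3-(methoxymethoxy)-6-[(1E,3E)-penta-1,3-dien-1-yl]phenoxy}-3-methylcyclohex-2-en-1-one
Conditions: Pd(OAc)2 (5 mol %), SPhos (10 mol %), K3PO4, THF–H2O, 35 °C
Reagents that add atoms: none
Why: Suzuki–Miyaura coupling of a di-ortho-substituted aryl iodide with an alkenyl boronate goes with retention of both double-bond geometries, and a biaryl phosphine ligand allows near-ambient temperature so that 12 is not exposed to heat.

Step 7
Reactants: 12 2-{2-acetyl-5-methoxy-3-(methoxymethoxy)-6-[(1E,3E)-penta-1,3-dien-1-yl]phenoxy}-3-methylcyclohex-2-en-1-one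
Product: 13 (1R,4R,5S,10S)-tetracyclic 2-en-9-one (Ar1-acetyl, Ar2-OMOM, Ar4-OMe; 1β-aryl, 10β-oxygen, 4β,5β-dimethyl; cis-fused dihydrobenzofuran on C1–C10)
Conditions: [Cu(t-Bu-box)](SbF6)2 (10 mol %, catalyst enantiomer chosen for the face that gives 13), CH2Cl2, −20 °C to rt
Reagents that add atoms: none
Why: Proposed new method: a cationic Cu(II)–bis(oxazoline) complex is meant to bind the C9 carbonyl and the adjacent enol ether oxygen of 12 as a five-membered chelate and lower the enone LUMO, so that the tethered (E,E)-diene adds in a concerted, asynchronous [4+2] at or below room temperature, with bond formation leading at C4–C5 (nucleophilic methyl-bearing diene terminus to the electrophilic β-carbon); the closest known reaction types are the thermal type 1 intramolecular Diels–Alder of benzo-tethered 1,3,8-nonatrienes and the Cu–bis(oxazoline)-catalysed enantioselective Diels–Alder of two-point-binding dienophiles, neither of which has been shown on a fully substituted 2-aryloxy enone. The dihydrofuran closes as the tether ring (three atoms Ar5–Ar6–O between diene C1 and dienophile C10, giving the fused five-membered ring through the C1–C10 bond), and ring A closes as the cyclohexene of the cycloaddition through C1–C10 and C4–C5. C1 and C4 are related by the E,E geometry of the diene (aryl cis to C15), C10 and C5 by the ring-fixed geometry of the enol ether (oxygen cis to C14), and C1 to C10 by the tether, which can only reach a cis-fused five-membered ring, so the all-cis array follows with no endo/exo choice left. The absolute configuration depends on the ligand alone, which must shield one face of the C10=C5 bond within the chelate. Regiochemistry is enforced by the tether and matches the polarity of both partners. The selectivity that has to be won is enantioface selectivity against the uncatalysed background, which is why 12 is made last under mild conditions and is not heated.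

Step 8
Reactants: 13 (1R,4R,5S,10S)-tetracyclic 2-en-9-one
Product: 14 saturated tetracyclic 9-ketone (2,3-dihydro-13; C1, C4, C5, C10 unchanged)
Conditions: H2 (3 atm), RhCl(PPh3)3 (10 mol %), PhH–EtOH, rt
Reagents that add atoms: none
Why: Homogeneous hydrogenation of the cis-disubstituted C2=C3 bond; a rhodium phosphine catalyst is chosen over palladium on carbon to avoid double-bond migration towards C1 or C4, so no stereocentre is touched, and the acetal and both ketones are inert.

Step 9
Reactants: 14 saturated tetracyclic 9-ketone
Product: 15 tetracyclic 7-en-9-one (Ar1-acetyl, Ar2-OMOM; C1, C4, C5, C10 unchanged)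
Conditions: Pd(TFA)2 (10 mol %), 4,5-diazafluoren-9-one (10 mol %), O2 (1 atm), DMSO, 80 °C
Reagents that add atoms: none
Why: Palladium(II)-catalysed aerobic α,β-dehydrogenation (palladium enolate, then β-hydride elimination); C10 is quaternary, so the enone can only form towards C7–C8, and the aryl methyl ketone has no β-hydrogen, which is why this enolate-free method replaces a silyl enol ether route.

Step 10
Reactants: 15 tetracyclic 7-en-9-one; 16 4-methoxybenzaldehyde
Product: 17 (E)-chalcone 7-en-9-one (Ar1-(4-methoxycinnamoyl), Ar2-OMOM)
Conditions: KOH, EtOH, 0 °C to rt (Ar)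
Reagents that add atoms: none
Why: Claisen–Schmidt condensation (aldol addition, then E1cB dehydration) at the acetyl methyl, the most acidic and least hindered C–H; ring B has no α-hydrogen at this stage (C8 is vinylic, C10 quaternary), and the E-enone is the thermodynamic product.

Step 11
Reactants: 17 (E)-chalcone 7-en-9-one
Product: 19 8β-hydroxy-6-en-9-one chalcone (Ar2-OMOM), via potassium dienolate 18 (not isolated)
Conditions: KHMDS, THF, −78 °C; 2-(phenylsulfonyl)-3-phenyloxaziridine, −78 °C; AcOH
Reagents that add atoms: 2-(phenylsulfonyl)-3-phenyloxaziridine, O=S(=O)(N1OC1c1ccccc1)c1ccccc1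
Why: γ-Deprotonation at C6, the only enolisable position left, gives the extended enolate 18, which takes up the electrophilic oxygen of the sulfonyloxaziridine at its α-carbon C8 (deconjugative α-hydroxylation of a dienolate). Attack is expected on the β face, away from the pseudoaxial C1 on C10, but the C8 configuration is erased in step 12.

Step 12
Reactants: 19 8β-hydroxy-6-en-9-one chalcone
Product: 20 6-ene-8,9-dione chalcone (Ar2-OMOM)
Conditions: DMP, NaHCO3, CH2Cl2, 0 °C to rt
Reagents that add atoms: none
Why: Dess–Martin oxidation of a secondary α-ketol to the 1,2-dione under buffered conditions; 20 cannot enolise (C5 and C10 quaternary, C7 vinylic), and the acetal and chalcone are untouched.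

Step 13
Reactants: 20 6-ene-8,9-dione chalcone
Product: 21 8α-hydroxy-6-en-9-one chalcone (Ar2-OMOM)
Conditions: NaBH4, CeCl3·7H2O, MeOH–THF, −78 °C
Reagents that add atoms: none
Why: Luche 1,2-reduction; of the three carbonyls C8 is the most accessible (C9 is flanked by the quaternary C10, the chalcone carbonyl by two ortho substituents). Hydride is expected on the β face, away from the pseudoaxial C1 on C10, which sets the 8α-hydroxyl.

Step 14
Reactants: 21 8α-hydroxy-6-en-9-one chalcone; 22 2,2-diiodopropane
Product: 23 8α-hydroxy-9-one chalcone with the 6α,7α-fused gem-dimethylcyclopropane (Ar2-OMOM)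
Conditions: Et2Zn, 22, CH2Cl2, −10 °C to rt
Reagents that add atoms: none
Why: Hydroxyl-directed Simmons–Smith-type isopropylidene transfer: the zinc alkoxide of the 8α-hydroxyl delivers the zinc carbenoid to the α face of C6=C7, the face that the axial C14 methyl also leaves open, so C6 and C7 are set together with the cyclopropane anti to C14. The electron-poor chalcone double bond does not react with the electrophilic carbenoid.

Step 15
Reactants: 23 8α-hydroxy-9-one chalcone with the 6α,7α-fused gem-dimethylcyclopropane
Product: 24 O-methoxymethyl ether of 25 (8,9-dione)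
Conditions: DMP, NaHCO3, CH2Cl2, rt
Reagents that add atoms: none
Why: Dess–Martin oxidation of the cyclopropyl carbinol next to the C9 ketone gives the 8,9-dione, which is not enolisable (C10 quaternary, C7 a cyclopropane carbon), so no stereocentre is at risk.

Step 16
Reactants: 24 O-methoxymethyl ether of 25
Product: 25 CNP0121765.1 (1R,4R,5R,6S,7R,10S in the labels above)
Conditions: HCl (1 M), MeOH–THF, rt
Reagents that add atoms: none
Why: Acid-catalysed acetal exchange; a methoxymethyl ether ortho to an aryl ketone is cleaved by very mild acid, under which the cyclopropyl dione and the chalcone should survive, and the freed hydroxyl is held by a hydrogen bond to the chalcone carbonyl.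

## Compound list

1 | 1-(2,6-dihydroxy-4-methoxyphenyl)ethan-1-one | CC(=O)c1c(O)cc(OC)cc1O | starting material
2 | 1-[2-hydroxy-4-methoxy-6-(methoxymethoxy)phenyl]ethan-1-one | CC(=O)c1c(O)cc(OC)cc1OCOC | intermediate
3 | 1-[2-hydroxy-3-iodo-4-methoxy-6-(methoxymethoxy)phenyl]ethan-1-one | CC(=O)c1c(O)c(I)c(OC)cc1OCOC | intermediate
4 | 3-methylcyclohex-2-en-1-one | CC1=CC(=O)CCC1 | starting material
5 | rac-6-methyl-7-oxabicyclo[4.1.0]heptan-2-one | CC12CCCC(=O)C1O2 | intermediate
6 | rac-trans-2-[2-acetyl-6-iodo-5-methoxy-3-(methoxymethoxy)phenoxy]-3-hydroxy-3-methylcyclohexan-1-one (not isolated) | CC(=O)c1c(OCOC)cc(OC)c(I)c1OC1C(=O)CCCC1(C)O | intermediate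
7 | 2-[2-acetyl-6-iodo-5-methoxy-3-(methoxymethoxy)phenoxy]-3-methylcyclohex-2-en-1-one | CC(=O)c1c(OCOC)cc(OC)c(I)c1OC1=C(C)CCCC1=O | intermediate
8 | (E)-but-2-enal | C/C=C/C=O | starting material
9 | bis(4,4,5,5-tetramethyl-1,3,2-dioxaborolan-2-yl)methane | CC1(C)OB(CB2OC(C)(C)C(C)(C)O2)OC1(C)C | starting material
10 | lithio-bis(4,4,5,5-tetramethyl-1,3,2-dioxaborolan-2-yl)methane (not isolated) | [Li]C(B1OC(C)(C)C(C)(C)O1)B1OC(C)(C)C(C)(C)O1 | intermediate
11 | 4,4,5,5-tetramethyl-2-[(1E,3E)-penta-1,3-dien-1-yl]-1,3,2-dioxaborolane | C/C=C/C=C/B1OC(C)(C)C(C)(C)O1 | intermediate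
12 | 2-{2-acetyl-5-methoxy-3-(methoxymethoxy)-6-[(1E,3E)-penta-1,3-dien-1-yl]phenoxy}-3-methylcyclohex-2-en-1-one | CC(=O)c1c(OCOC)cc(OC)c(/C=C/C=C/C)c1OC1=C(C)CCCC1=O | intermediate
13 | (1R,4R,5S,10S)-tetracyclic 2-en-9-one, Ar1-acetyl, Ar2-OMOM, Ar4-OMe, all-cis aryl/O/C14/C15 | CC(=O)c1c(OCOC)cc(OC)c2c1O[C@]13C(=O)CCC[C@@]1(C)[C@H](C)C=C[C@H]23 | intermediate
14 | saturated tetracyclic 9-ketone (2,3-dihydro-13) | CC(=O)c1c(OCOC)cc(OC)c2c1O[C@]13C(=O)CCC[C@@]1(C)[C@H](C)CC[C@H]23 | intermediate
15 | tetracyclic 7-en-9-one, Ar1-acetyl, Ar2-OMOM | CC(=O)c1c(OCOC)cc(OC)c2c1O[C@]13C(=O)C=CC[C@@]1(C)[C@H](C)CC[C@H]23 | intermediate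
16 | 4-methoxybenzaldehyde | COc1ccc(C=O)cc1 | starting material
17 | (E)-chalcone 7-en-9-one, Ar2-OMOM | COc1ccc(/C=C/C(=O)c2c(OCOC)cc(OC)c3c2O[C@]24C(=O)C=CC[C@@]2(C)[C@H](C)CC[C@H]34)cc1 | intermediate
18 | potassium 6,8-dien-9-olate of 17 (not isolated) | COc1ccc(/C=C/C(=O)c2c(OCOC)cc(OC)c3c2O[C@]24C([O-])=CC=C[C@@]2(C)[C@H](C)CC[C@H]34)cc1.[K+] | intermediate
19 | 8β-hydroxy-6-en-9-one chalcone, Ar2-OMOM | COc1ccc(/C=C/C(=O)c2c(OCOC)cc(OC)c3c2O[C@]24C(=O)[C@H](O)C=C[C@@]2(C)[C@H](C)CC[C@H]34)cc1 | intermediate
20 | 6-ene-8,9-dione chalcone, Ar2-OMOM | COc1ccc(/C=C/C(=O)c2c(OCOC)cc(OC)c3c2O[C@]24C(=O)C(=O)C=C[C@@]2(C)[C@H](C)CC[C@H]34)cc1 | intermediate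
21 | 8α-hydroxy-6-en-9-one chalcone, Ar2-OMOM | COc1ccc(/C=C/C(=O)c2c(OCOC)cc(OC)c3c2O[C@]24C(=O)[C@@H](O)C=C[C@@]2(C)[C@H](C)CC[C@H]34)cc1 | intermediate
22 | 2,2-diiodopropane | CC(C)(I)I | starting material
23 | 8α-hydroxy-9-one chalcone with the 6α,7α-fused gem-dimethylcyclopropane, Ar2-OMOM | COc1ccc(/C=C/C(=O)c2c(OCOC)cc(OC)c3c2O[C@]24C(=O)[C@@H](O)[C@@H]5[C@@H](C5(C)C)[C@@]2(C)[C@H](C)CC[C@H]34)cc1 | intermediate
24 | O-methoxymethyl ether of 25 | COc1ccc(/C=C/C(=O)c2c(OCOC)cc(OC)c3c2O[C@]24C(=O)C(=O)[C@@H]5[C@@H](C5(C)C)[C@@]2(C)[C@H](C)CC[C@H]34)cc1 | intermediate
25 | CNP0121765.1 | COc1ccc(/C=C/C(=O)c2c(O)cc(OC)c3c2O[C@]24C(=O)C(=O)[C@@H]5[C@@H](C5(C)C)[C@@]2(C)[C@H](C)CC[C@H]34)cc1 | target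

## Step count and least certain steps

Total step count: 16. Longest linear sequence: 14 steps (from 1 through steps 1, 2, 4 and 6 to 16; steps 3 and 5 make the side fragments 5 and 11).

**Step 7 (key step, Proposed new method).** The most likely failures are poor enantioface discrimination, sequestration of the copper by the acetyl and acetal oxygens, and an uncatalysed thermal background cycloaddition that erodes the enantiomeric purity. Acid-induced oligomerisation of the electron-rich diene is also possible. Fallback with known chemistry: 12 is heated in toluene (about 140 °C, BHT) without catalyst. The thermal type 1 intramolecular Diels–Alder gives the same relative configuration as a racemate, 13 together with its enantiomer ent-13 F1. The two are separated by preparative chromatography on a chiral stationary phase, and 13 re-enters the route at step 8.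

**Step 14.** Carbenoid transfer to a cis-disubstituted alkene next to a quaternary carbon may be slow, so that the isopropylidene carbenoid decomposes first. The zinc alkoxide may also isomerise the β,γ-unsaturated ketol to the conjugated dione enol before cyclopropanation. Fallback: the approach changes from carbenoid transfer to dipolar cycloaddition, starting from 20. 2-Diazopropane F3 (from acetone hydrazone and silver oxide) adds across the electron-poor C6=C7 bond of the ene-dione, on the α face anti to the axial C14, to give pyrazoline F2. Photochemical nitrogen extrusion then gives 24 directly, re-entering at step 16. The chalcone is a far weaker dipolarophile, and any E/Z scrambling on irradiation would be corrected by iodine-catalysed equilibration.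

**Step 13.** Hydride may go to the wrong carbonyl (C9 or the chalcone) or to the α face of C8, which would give back the 8β-alcohol. Fallback: the C8 configuration is inverted by substitution, not by redox, starting from 19. A Mitsunobu reaction with 4-nitrobenzoic acid (DIAD, PPh3) gives the 8α-(4-nitrobenzoate) F4, and mild methanolysis (K2CO3, MeOH, 0 °C) gives 21, which re-enters at step 14.

**Step 4.** The hindered, chelated phenoxide may fail to open the epoxide, so that base-induced self-condensation of 5 takes over. Fallback: the C10–O bond is made by carbenoid O–H insertion, starting from 3.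
- Rhodium(II) acetate-catalysed insertion of the carbenoid from 2-diazocyclohexane-1,3-dione F5 (diazo transfer to cyclohexane-1,3-dione) into the phenol O–H gives the 2-aryloxy-1,3-dione F6.
- Triflic anhydride and 2,6-lutidine give the vinylogous triflate F7.
- Addition–elimination of lithium dimethylcuprate at −78 °C installs the C14 methyl and gives 7, which re-enters at step 6.

**Step 11.** The dienolate or the amide base may attack the chalcone, oxygenation may occur at C6, or the product may be over-oxidised. Fallback: a neutral Rubottom sequence from 17 avoids a metal dienolate in the presence of the chalcone. Soft enolisation (TBSOTf, Et3N) gives the silyl dienol ether F8. Dimethyldioxirane at −78 °C epoxidises the C8=C9 enol ether bond and silyl migration gives the 8-silyloxy ketone F9. HF·pyridine then gives 19, which re-enters at step 12.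

## Further compounds

F1 | step 7 | ent-13, (1S,4S,5R,10R)-tetracyclic 2-en-9-one | CC(=O)c1c(OCOC)cc(OC)c2c1O[C@@]13C(=O)CCC[C@]1(C)[C@@H](C)C=C[C@@H]23
F2 | step 14 | Δ1-pyrazoline from 20 (C11 on C6, N on C7, both α) | COc1ccc(/C=C/C(=O)c2c(OCOC)cc(OC)c3c2O[C@]24C(=O)C(=O)[C@@H]5[C@@H](C(C)(C)N=N5)[C@@]2(C)[C@H](C)CC[C@H]34)cc1
F3 | step 14 | 2-diazopropane | CC(C)=[N+]=[N-]
F4 | step 13 | 8α-(4-nitrobenzoyloxy)-6-en-9-one chalcone, Ar2-OMOM | COc1ccc(/C=C/C(=O)c2c(OCOC)cc(OC)c3c2O[C@]24C(=O)[C@@H](OC(=O)c5ccc(cc5)[N+](=O)[O-])C=C[C@@]2(C)[C@H](C)CC[C@H]34)cc1
F5 | step 4 | 2-diazocyclohexane-1,3-dione | O=C1CCCC(=O)C1=[N+]=[N-]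
F6 | step 4 | 2-[2-acetyl-6-iodo-5-methoxy-3-(methoxymethoxy)phenoxy]cyclohexane-1,3-dione | CC(=O)c1c(OCOC)cc(OC)c(I)c1OC1C(=O)CCCC1=O
F7 | step 4 | 2-[2-acetyl-6-iodo-5-methoxy-3-(methoxymethoxy)phenoxy]-3-oxocyclohex-1-en-1-yl trifluoromethanesulfonate | CC(=O)c1c(OCOC)cc(OC)c(I)c1OC1=C(OS(=O)(=O)C(F)(F)F)CCCC1=O
F8 | step 11 | 9-(tert-butyldimethylsilyloxy)-6,8-diene from 17 | COc1ccc(/C=C/C(=O)c2c(OCOC)cc(OC)c3c2O[C@]24C(O[Si](C)(C)C(C)(C)C)=CC=C[C@@]2(C)[C@H](C)CC[C@H]34)cc1
F9 | step 11 | 8β-(tert-butyldimethylsilyloxy)-6-en-9-one chalcone | COc1ccc(/C=C/C(=O)c2c(OCOC)cc(OC)c3c2O[C@]24C(=O)[C@H](O[Si](C)(C)C(C)(C)C)C=C[C@@]2(C)[C@H](C)CC[C@H]34)cc1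
A1 | alternative 1 | 4-methyl-4-[(2-configured)-5-oxopentan-2-yl]cyclohexa-2,5-dien-1-one (Stetter precursor) | O=CCC[C@@H](C)C1(C)C=CC(=O)C=C1
A2 | alternative 1 | cis-fused 4,5-dimethyl-octal-6-ene-1,8-dione | O=C1CC[C@@H](C)[C@]2(C)C=CC(=O)C[C@H]12
A3 | alternative 2 | tert-butyldimethylsilyl ketene acetal of the C1/C10 cis-fused aristolane butyrolactone (C8 dioxolane) | CC(C)(C)[Si](C)(C)OC1O[C@]23CC4(OCCO4)[C@@H]5[C@@H](C5(C)C)[C@@]2(C)[C@H](C)CC[C@@H]3C=1
A4 | alternative 2 | 3-acetyl-4-(benzyloxy)-6-methoxy-2H-pyran-2-one | CC(=O)C1=C(OCc2ccccc2)C=C(OC)OC1=O
A5 | alternative 2 | aristolane-fused acetyl dihydrobenzofuran (benzyl ether, C8 ketal) | CC(=O)c1c(OCc2ccccc2)cc(OC)c2c1O[C@]13CC4(OCCO4)[C@@H]5[C@@H](C5(C)C)[C@@]1(C)[C@H](C)CC[C@H]23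
A6 | alternative 3 | 3-vinylbenzofuran-2-yl dione tethered to the cis-(E)-but-2-en-2-yl dimethylcyclopropane | CC(=O)c1c(O)cc(OC)c2c(C=C)c(C(=O)C(=O)[C@@H]3[C@@H](C3(C)C)/C(C)=C/C)oc12
A7 | alternative 3 | 1,2-didehydro aristolane-dione fused to the benzofuran | CC(=O)c1c(O)cc(OC)c2c1O[C@]13C(=O)C(=O)[C@@H]4[C@@H](C4(C)C)[C@@]1(C)[C@H](C)CC=C23
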